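**Plan** (locants are those of the 2,3-dihydro-1-benzofuran ring of the target)

- Cuts, in retrosynthetic order: the two bonds of the CH2 bridge between C5 and pyranone C3; the C7–acyl bond; C3–C2 together with O1–C7a; last C3a–C3. This leaves 5-fluororesorcinol, methacrolein, (S)-2-methylbutanoic acid, one-carbon reagents, pentan-3-one and malonyl dichloride.
- Forward: the benzene ring is bought and dressed (MOM ethers, two bromines flanking fluorine, one of them exchanged for CH2Br). The dihydrofuran ring is then closed in one operation, the bromine left at C7 is exchanged for the acyl group, and the separately made pyranone ring is joined through CH2 in the last step.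
- Enabling feature: C2 is bonded both to the benzylic C3 and to O1, and O1 sits on C7a, the ring carbon ortho to C3a. C7a is meta to the oxygens on C4 and C6, so a fluoride there is not deactivated by them. The C3/C7a pair can therefore act as a carbanion/aryl-electrophile unit that takes up the C=O of methacrolein across carbon and oxygen (formal [3+2]).
- Stereochemistry: C2 (S) is set in the key step by a chiral ligand on chromium. The (S)-2-methylbutanoyl center is bought as (S)-2-methylbutanoic acid and introduced by a non-enolising ketone synthesis.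

Key step: step 5

Assumption: the (S)-configured ligand is taken to give the (2S)-carbinol; if the sense of induction is the opposite, the (R)-ligand is used.

Step 1
Reactants: 1 5-fluorobenzene-1,3-diol
Product: 2 1-fluoro-3,5-bis(methoxymethoxy)benzene
Conditions: MOMCl (2.5 equiv), i-Pr2NEt, CH2Cl2, 0 °C to rt
Reagents that add atoms: chloromethyl methyl ether (MOMCl), COCCl
Why: Williamson-type O-alkylation of both phenols with the α-chloro ether should give base-stable methoxymethyl acetals that survive the organometallic steps and keep the ring oxygens from becoming phenoxides.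

Step 2
Reactants: 2 1-fluoro-3,5-bis(methoxymethoxy)benzene
Product: 3 2,4-dibromo-3-fluoro-1,5-bis(methoxymethoxy)benzene
Conditions: NBS (2.05 equiv), MeCN, 0 °C to rt
Reagents that add atoms: N-bromosuccinimide, O=C1CCC(=O)N1Br
Why: Electrophilic aromatic bromination should enter twice at the two equivalent carbons that flank fluorine, each ortho to one OMOM group and para to the other, because the remaining carbon between the two OMOM groups is the most hindered site.

Step 3
Reactants: 3 2,4-dibromo-3-fluoro-1,5-bis(methoxymethoxy)benzene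
Product: 5 [3-bromo-2-fluoro-4,6-bis(methoxymethoxy)phenyl]methanol, via arylmagnesium chloride 4 (not isolated)
Conditions: i-PrMgCl·LiCl (1.05 equiv), THF, −15 °C; then (CH2O)n, −15 °C to rt; H2O
Reagents that add atoms: paraformaldehyde (formaldehyde), C=O
Why: Bromine–magnesium exchange at one of the two equivalent C–Br bonds (the electron-rich arylmagnesium 4 should resist a second exchange and not lose fluoride at this temperature) followed by Grignard addition to formaldehyde installs the future C3 between fluorine and OMOM.

Step 4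
Reactants: 5 [3-bromo-2-fluoro-4,6-bis(methoxymethoxy)phenyl]methanol
Product: 6 1-bromo-3-(bromomethyl)-2-fluoro-4,6-bis(methoxymethoxy)benzene
Conditions: CBr4, PPh3, CH2Cl2, 0 °C; used crude
Reagents that add atoms: carbon tetrabromide, BrC(Br)(Br)Br
Why: The Appel reaction converts the primary benzylic alcohol into the bromide under neutral conditions that leave the acetals intact.

Step 5
Reactants: 6 1-bromo-3-(bromomethyl)-2-fluoro-4,6-bis(methoxymethoxy)benzene, 7 2-methylprop-2-enal (methacrolein)
Product: 11 (2S)-7-bromo-4,6-bis(methoxymethoxy)-2-(prop-1-en-2-yl)-2,3-dihydro-1-benzofuran, via benzylchromium dichloride 8 (not isolated), via silyl ether 9 (not isolated), via cesium alkoxide 10 (not isolated)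
Conditions: CrCl2 (10 mol %), (S)-N-[2-(4-isopropyl-4,5-dihydro-1,3-oxazol-2-yl)-6-methylphenyl]methanesulfonamide (12 mol %), Et3N (25 mol %), Mn powder (2 equiv), TMSCl (1.2 equiv), MeCN/THF, 0 °C to rt, slow addition of 6; filtration through Celite and change of solvent without purification; then CsF (1.5 equiv), 18-crown-6 (cat.), DMF, 70 °C
Reagents that add atoms: none
Why: Proposed new method: two single-electron transfers from divalent chromium (regenerated by Mn) to the benzylic C–Br bond of 6 should give the σ-benzyl trivalent chromium species 8 carrying the chiral sulfonamide–oxazoline ligand, which adds 1,2 to chromium-bound methacrolein (C3–C2 bond) before TMSCl turns the chromium alkoxide over to silyl ether 9; fluoride then unmasks alkoxide 10, which closes the dihydrofuran ring by 5-exo-trig addition–elimination (SNAr) at C7a with loss of fluoride (O1–C7a bond). The closest known reaction types are the catalytic enantioselective Nozaki–Hiyama–Kishi additions of allyl, alkenyl and alkyl halides with ligands of this class, the racemic addition of benzylchromium reagents to aldehydes, and fluoride-mediated aryl ether formation from silyl ethers and aryl fluorides; new here are a benzylic halide as the enantioselective partner and the telescoped ring closure. The only new stereocenter, C2, is set in the C–C bond-forming event by the ligand on chromium, which should shield one face of the coordinated aldehyde, and the ring closure does not touch it. The step needs 1,2- over 1,4-addition (inherent to organochromium reagents), benzylic over aryl C–Br activation (divalent chromium does not insert into aryl bromides without nickel) and ring closure at one carbon only: C7a is the sole C–F carbon, lies ortho to the benzylic arm, is flanked by bromine and is meta to both OMOM groups, so the ring donors do not deactivate it.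

Step 6
Reactants: 12 (2S)-2-methylbutanoic acid
Product: 14 (2S)-N-methoxy-N,2-dimethylbutanamide, via acyl imidazole 13 (not isolated)
Conditions: CDI, CH2Cl2, 0 °C to rt; then MeNH(OMe)·HCl, rt
Reagents that add atoms: N,O-dimethylhydroxylamine hydrochloride, CNOC.Cl
Why: Amide coupling through the acyl imidazole should give the Weinreb amide without enolisation of the α-stereocenter, which is taken unchanged from the commercial (S)-acid.

Step 7
Reactants: 11 (2S)-7-bromo-4,6-bis(methoxymethoxy)-2-(prop-1-en-2-yl)-2,3-dihydro-1-benzofuran, 14 (2S)-N-methoxy-N,2-dimethylbutanamide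
Product: 17 (2S)-1-[(2S)-4,6-bis(methoxymethoxy)-2-(prop-1-en-2-yl)-2,3-dihydro-1-benzofuran-7-yl]-2-methylbutan-1-one, via aryllithium 15 (not isolated), via lithium aminal alkoxide 16 (not isolated)
Conditions: n-BuLi (1.05 equiv), THF, −78 °C; then 14, −78 to 0 °C; H2O
Reagents that add atoms: none
Why: Bromine–lithium exchange is faster than any deprotonation at −78 °C and the Weinreb ketone synthesis stops at the chelated adduct 16 until work-up, so the acyl group should enter only at C7 without over-addition or enolisation of the (S)-center.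

Step 8
Reactants: 17 (2S)-1-[(2S)-4,6-bis(methoxymethoxy)-2-(prop-1-en-2-yl)-2,3-dihydro-1-benzofuran-7-yl]-2-methylbutan-1-one
Product: 18 (2S)-1-[(2S)-4,6-dihydroxy-2-(prop-1-en-2-yl)-2,3-dihydro-1-benzofuran-7-yl]-2-methylbutan-1-one
Conditions: p-TsOH·H2O (cat.), MeOH, 40 °C
Reagents that add atoms: none
Why: Acid-catalysed acetal exchange with methanol removes both MOM groups (the one next to the ketone with carbonyl assistance) under conditions mild enough to spare the allylic aryl ether and the isopropenyl group.

Step 9
Reactants: 19 pentan-3-one, 20 propanedioyl dichloride (malonyl dichloride)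
Product: 21 6-ethyl-4-hydroxy-5-methyl-2H-pyran-2-one
Conditions: no solvent, rt, 48 h; then H2O
Reagents that add atoms: none
Why: C-acylation of the ketone enol by the diacid chloride followed by O-acylation of the enol oxygen (the known ketone–malonyl dichloride route to 4-hydroxy-2-pyranones) builds the pyranone ring in one step, and the symmetric ketone allows only one regiochemistry.

Step 10
Reactants: 18 (2S)-1-[(2S)-4,6-dihydroxy-2-(prop-1-en-2-yl)-2,3-dihydro-1-benzofuran-7-yl]-2-methylbutan-1-one, 21 6-ethyl-4-hydroxy-5-methyl-2H-pyran-2-one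
Product: 24 3-{[(2S)-4,6-dihydroxy-7-[(2S)-2-methylbutanoyl]-2-(prop-1-en-2-yl)-2,3-dihydro-1-benzofuran-5-yl]methyl}-6-ethyl-4-hydroxy-5-methyl-2H-pyran-2-one, via Mannich base hydroiodide 22 (not isolated), via methylidenepyrandione 23 (not isolated)
Conditions: Eschenmoser's salt (1.0 equiv) and 21, MeCN, rt; then 18, 50 °C
Reagents that add atoms: Eschenmoser's salt (dimethylmethylideneammonium iodide), C=[N+](C)C.[I-]
Why: A Mannich reaction at C3 of the pyranone followed by loss of dimethylamine gives the Michael acceptor 23, which should be attacked by C5 of 18, the only unsubstituted ring carbon and ortho to two hydroxyl groups, to form the methylene bridge (the known way to join acylphloroglucinols to 4-hydroxypyranones).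

**Compound list**

1 | 5-fluorobenzene-1,3-diol | Oc1cc(O)cc(F)c1 | starting material
2 | 1-fluoro-3,5-bis(methoxymethoxy)benzene | COCOc1cc(F)cc(OCOC)c1 | intermediate
3 | 2,4-dibromo-3-fluoro-1,5-bis(methoxymethoxy)benzene | COCOc1cc(OCOC)c(Br)c(F)c1Br | intermediate
4 | [3-bromo-2-fluoro-4,6-bis(methoxymethoxy)phenyl]magnesium chloride | COCOc1cc(OCOC)c(Br)c(F)c1[Mg]Cl | intermediate (not isolated)
5 | [3-bromo-2-fluoro-4,6-bis(methoxymethoxy)phenyl]methanol | COCOc1cc(OCOC)c(Br)c(F)c1CO | intermediate
6 | 1-bromo-3-(bromomethyl)-2-fluoro-4,6-bis(methoxymethoxy)benzene | COCOc1cc(OCOC)c(Br)c(F)c1CBr | intermediate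
7 | 2-methylprop-2-enal (methacrolein) | C=C(C)C=O | starting material
8 | {[3-bromo-2-fluoro-4,6-bis(methoxymethoxy)phenyl]methyl}chromium dichloride (trivalent chromium; chiral ligand and solvent on chromium not drawn) | COCOc1cc(OCOC)c(Br)c(F)c1C[Cr](Cl)Cl | intermediate (not isolated)
9 | {[(2S)-1-[3-bromo-2-fluoro-4,6-bis(methoxymethoxy)phenyl]-3-methylbut-3-en-2-yl]oxy}trimethylsilane | C=C(C)[C@@H](O[Si](C)(C)C)Cc1c(F)c(Br)c(OCOC)cc1OCOC | intermediate (not isolated)
10 | cesium (2S)-1-[3-bromo-2-fluoro-4,6-bis(methoxymethoxy)phenyl]-3-methylbut-3-en-2-olate | C=C(C)[C@@H]([O-])Cc1c(F)c(Br)c(OCOC)cc1OCOC.[Cs+] | intermediate (not isolated)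
11 | (2S)-7-bromo-4,6-bis(methoxymethoxy)-2-(prop-1-en-2-yl)-2,3-dihydro-1-benzofuran | C=C(C)[C@@H]1Cc2c(OCOC)cc(OCOC)c(Br)c2O1 | intermediate
12 | (2S)-2-methylbutanoic acid | CC[C@H](C)C(=O)O | starting material
13 | (2S)-1-(1H-imidazol-1-yl)-2-methylbutan-1-one | CC[C@H](C)C(=O)n1ccnc1 | intermediate (not isolated)
14 | (2S)-N-methoxy-N,2-dimethylbutanamide | CC[C@H](C)C(=O)N(C)OC | intermediate
15 | [(2S)-4,6-bis(methoxymethoxy)-2-(prop-1-en-2-yl)-2,3-dihydro-1-benzofuran-7-yl]lithium | C=C(C)[C@@H]1Cc2c(OCOC)cc(OCOC)c([Li])c2O1 | intermediate (not isolated)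
16 | lithium (2S)-1-[(2S)-4,6-bis(methoxymethoxy)-2-(prop-1-en-2-yl)-2,3-dihydro-1-benzofuran-7-yl]-1-[methoxy(methyl)amino]-2-methylbutan-1-olate (carbinol carbon not defined) | C=C(C)[C@@H]1Cc2c(OCOC)cc(OCOC)c(C([O-])(N(C)OC)[C@@H](C)CC)c2O1.[Li+] | intermediate (not isolated)
17 | (2S)-1-[(2S)-4,6-bis(methoxymethoxy)-2-(prop-1-en-2-yl)-2,3-dihydro-1-benzofuran-7-yl]-2-methylbutan-1-one | C=C(C)[C@@H]1Cc2c(OCOC)cc(OCOC)c(C(=O)[C@@H](C)CC)c2O1 | intermediate
18 | (2S)-1-[(2S)-4,6-dihydroxy-2-(prop-1-en-2-yl)-2,3-dihydro-1-benzofuran-7-yl]-2-methylbutan-1-one | C=C(C)[C@@H]1Cc2c(O)cc(O)c(C(=O)[C@@H](C)CC)c2O1 | intermediate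
19 | pentan-3-one | CCC(=O)CC | starting material
20 | propanedioyl dichloride (malonyl dichloride) | O=C(Cl)CC(=O)Cl | starting material
21 | 6-ethyl-4-hydroxy-5-methyl-2H-pyran-2-one | CCc1oc(=O)cc(O)c1C | intermediate
22 | 3-[(dimethylamino)methyl]-6-ethyl-4-hydroxy-5-methyl-2H-pyran-2-one hydroiodide | CCc1oc(=O)c(C[NH+](C)C)c(O)c1C.[I-] | intermediate (not isolated)
23 | 6-ethyl-5-methyl-3-methylidene-2H-pyran-2,4(3H)-dione | CCC1=C(C)C(=O)C(=C)C(=O)O1 | intermediate (not isolated)
24 | 3-{[(2S)-4,6-dihydroxy-7-[(2S)-2-methylbutanoyl]-2-(prop-1-en-2-yl)-2,3-dihydro-1-benzofuran-5-yl]methyl}-6-ethyl-4-hydroxy-5-methyl-2H-pyran-2-one | C=C(C)[C@@H]1Cc2c(O)c(Cc3c(O)c(C)c(CC)oc3=O)c(O)c(C(=O)[C@@H](C)CC)c2O1 | target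

**Total step count:** 10

**Longest linear sequence:** 8 steps (steps 1, 2, 3, 4, 5, 7, 8 and 10, from 1 to 24)

**Steps most likely to fail**

1. Step 5 (proposed new method). Possible failures:
   - poor facial selectivity in the benzyl transfer to the aldehyde;
   - reductive homocoupling of the benzylic bromide;
   - pinacol-type reduction of the enal by divalent chromium;
   - acetal cleavage by silyl halide;
   - slow ring closure, leaving time for base-induced migration of the isopropenyl double bond.

   Fallback, all known reaction types: it sets out from 6. Stoichiometric CrCl2 in THF without ligand (the known racemic benzylchromium addition, through 8) and 7 give, after aqueous work-up, racemic 1-[3-bromo-2-fluoro-4,6-bis(methoxymethoxy)phenyl]-3-methylbut-3-en-2-ol F1. Dess–Martin periodinane (NaHCO3, CH2Cl2) oxidises it to 1-[3-bromo-2-fluoro-4,6-bis(methoxymethoxy)phenyl]-3-methylbut-3-en-2-one F2. CBS reduction with (R)-Me-CBS [(R)-1-methyl-3,3-diphenyltetrahydro-1H,3H-pyrrolo[1,2-c][1,3,2]oxazaborole] and catecholborane in toluene at −78 °C, with the α-branched alkenyl group as the large substituent, should give (2S)-1-[3-bromo-2-fluoro-4,6-bis(methoxymethoxy)phenyl]-3-methylbut-3-en-2-ol F3. KOtBu (1.05 equiv) and 18-crown-6 in THF at 50 °C then close the ring by alkoxide SNAr, and the route is rejoined at 11.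

2. Step 7. Possible failures: slow addition of the doubly ortho-substituted aryllithium to the α-branched amide, with competing proton transfer from the amide α-position that would also erode the (S)-center.

   Fallback: it sets out from 11, which is converted to 15 as before. The electrophile is changed to the less hindered (2S)-2-methylbutanal F4, made just before use from commercial (2S)-2-methylbutan-1-ol (CC[C@H](C)CO) with TEMPO/PhI(OAc)2. Addition at −78 °C gives (2S)-1-[(2S)-4,6-bis(methoxymethoxy)-2-(prop-1-en-2-yl)-2,3-dihydro-1-benzofuran-7-yl]-2-methylbutan-1-ol F5 as a mixture of carbinol epimers. Buffered Dess–Martin oxidation removes the extra center and the route is rejoined at 17.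

3. Step 10. Possible failures: self-condensation of the pyranone-derived electrophile to the methylene-bis-pyranone, and acid-promoted opening of the allylic aryl ether during the coupling.

   Fallback: it sets out from 18 and reverses the roles of the partners. Eschenmoser's salt in MeCN at rt aminomethylates C5 of 18 to give (2S)-1-[(2S)-5-[(dimethylamino)methyl]-4,6-dihydroxy-2-(prop-1-en-2-yl)-2,3-dihydro-1-benzofuran-7-yl]-2-methylbutan-1-one hydroiodide F6, which is isolated. Heating F6 with 21 in dioxane at 80 °C expels dimethylamine to give the ortho-quinone methide (2S)-7-[(2S)-2-methylbutanoyl]-6-hydroxy-5-methylidene-2-(prop-1-en-2-yl)-2,3-dihydro-1-benzofuran-4(5H)-one F7. F7 is trapped at its methylidene carbon by C3 of 21, and the route is rejoined at 24.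

**Further compounds**

F1 | step 5 | rac-1-[3-bromo-2-fluoro-4,6-bis(methoxymethoxy)phenyl]-3-methylbut-3-en-2-ol | C=C(C)C(O)Cc1c(F)c(Br)c(OCOC)cc1OCOC
F2 | step 5 | 1-[3-bromo-2-fluoro-4,6-bis(methoxymethoxy)phenyl]-3-methylbut-3-en-2-one | C=C(C)C(=O)Cc1c(F)c(Br)c(OCOC)cc1OCOC
F3 | step 5 | (2S)-1-[3-bromo-2-fluoro-4,6-bis(methoxymethoxy)phenyl]-3-methylbut-3-en-2-ol | C=C(C)[C@@H](O)Cc1c(F)c(Br)c(OCOC)cc1OCOC
F4 | step 7 | (2S)-2-methylbutanal | CC[C@H](C)C=O
F5 | step 7 | (2S)-1-[(2S)-4,6-bis(methoxymethoxy)-2-(prop-1-en-2-yl)-2,3-dihydro-1-benzofuran-7-yl]-2-methylbutan-1-ol (both carbinol epimers) | C=C(C)[C@@H]1Cc2c(OCOC)cc(OCOC)c(C(O)[C@@H](C)CC)c2O1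
F6 | step 10 | (2S)-1-[(2S)-5-[(dimethylamino)methyl]-4,6-dihydroxy-2-(prop-1-en-2-yl)-2,3-dihydro-1-benzofuran-7-yl]-2-methylbutan-1-one hydroiodide | C=C(C)[C@@H]1Cc2c(O)c(C[NH+](C)C)c(O)c(C(=O)[C@@H](C)CC)c2O1.[I-]
F7 | step 10 | (2S)-7-[(2S)-2-methylbutanoyl]-6-hydroxy-5-methylidene-2-(prop-1-en-2-yl)-2,3-dihydro-1-benzofuran-4(5H)-one | C=C(C)[C@@H]1CC2=C(O1)C(C(=O)[C@@H](C)CC)=C(O)C(=C)C2=O
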